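The readings are simulated from invented constants; the scatter is artificial.

**The fork.** Substrate does not vanish: each molecule that leaves the substrate column has become target or something else, so I follow one molecule and ask its chance at the fork. Both proposed steps that consume substrate take dissolved gas, so substrate and gas should cancel from that chance, while catalyst should not. I call s the target found per substrate gone, the selectivity; isomer is unread, so it counts as lost.

common to all: gas phase 9.2 mM (held)
- Wednesday's: substrate 0.067 M; catalyst 2.5 mM; run made earlier
- Monday's: substrate 0.15 M; catalyst 2.5 mM; run made earlier
- Thursday's: substrate 0.10 M; catalyst 5 mM; run made earlier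
- flask: substrate 0.10 M; catalyst 2.5 mM; time 2.5 h

- Wednesday's (time / h: target / %, substrate / %): 0.250: 3.2, 87.5; 0.417: 9.1, 83.0; 0.833: 17.7, 64.7; 1.50: 26.4, 40.0; 3.00: 40.6, 11.4
- Monday's (time / h: target / %, substrate / %): 0.667: 11.3, 80.0; 1.33: 19.5, 61.9; 2.00: 27.2, 45.0; 2.50: 32.4, 30.8; 3.00: 34.5, 22.0
- Thursday's (time / h: target / %, substrate / %): 0.667: 16.9, 71.5; 1.33: 34.4, 43.3; 2.00: 45.4, 23.6; 2.50: 53.6, 13.7; 3.00: 55.0, 7.6

(standard deviation of a reading: 1 percentage point)

- at the start none of the gas is dissolved
- steps that have been proposed: substrate + dissolved gas + catalyst -> catalyst + target; target + catalyst <-> isomer of the product + catalyst; gas phase <-> dissolved gas; substrate + dissolved gas -> uncatalysed product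

- west: doubling the transfer coefficient of the gas phase, all else as stated
- south-east: doubling the saturation concentration of gas phase, all else as stated
- north: doubling the amount of catalyst, all else as stated

- amount of target at 2.5 h, in percent of the substrate charged
- the change that raises the amount of target at 2.5 h, in percent of the substrate charged most ("none" if none brings more than 2 percentage points) (west / south-east / north / none)
- amount of target at 2.5 h, in percent of the substrate charged, after north

**Reading s.** At the last readings s is 0.458 in Wednesday's run and 0.442 in Monday's, nearly equal, though Monday's charge is twice Wednesday's. So I take 0.450 at 2.5 mM. As odds this is 0.819: the fork odds o, target against whatever else the substrate became. Thursday's run, with the readings either side of 2.5 h, gives s of 0.595, so odds of 1.47, twice those at half its catalyst.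

**First way.** Wednesday's substrate, decaying exponentially between its last readings, stands near 17.3% at 2.5 h; Monday's reads 30.8%. The flask's charge lies 0.398 of the way between, which leaves 22.7% substrate. Then s on the substrate gone gives 34.8% target.

**Second way.** The target column, interpolated straight, gives Wednesday 35.9% against Monday's 32.4%, so 34.5% at the same position. The two differ by less than the scatter, but both lean on Wednesday's last target reading, so this is a partial check. I commit to the first.

**Where they part.** North is Thursday's recipe. The share on its substrate gone gives 51.3%, but the reading says 53.6%. I distrust the reading: target climbs 8.2 percentage points into it and 1.4 points out of it, a kink. Changes of gas should keep s, so I reckon them at 45.0% with the substrate consumed entirely, less than my figure for north.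

**The result.** The forecast says 35% (32% to 38%), north as the best change, and 51.5% after it (49% to 54%), holding that “West or south-east only speed consumption without changing selectivity”. The flask gives 35.3% and 51.2% after north, which gains 16 points, against 9.2 points for south-east and 4.5 points for west.

    substrate + dissolved gas + catalyst → catalyst + target (k = 26700 M⁻² h⁻¹)
    target + catalyst ⇌ isomer of the product + catalyst, rate k2*[catalyst]*[target] forward; the back reaction follows from the equilibrium constant (K = 0.209, k = 525 M⁻¹ h⁻¹)
    gas phase ⇌ dissolved gas, rate k3*(csat - [dissolved gas]) (kL = 7.70 h⁻¹)
    substrate + dissolved gas → uncatalysed product (k = 54.5 M⁻¹ h⁻¹)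

**Second flask.** This flask ends with s at 0.459. A neighbouring flask holds 0.0010 M catalyst, its other charges and time unchanged. Scaling the fork odds with catalyst gives 0.328, which is a share of 0.247. The neighbour keeps 33% of its substrate, so that share predicts 16.5% target. It holds 18.5% target beside 44.7% uncatalysed product.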